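**Strategy**

Everything rests on disconnecting the side-chain ketone carbon from the CH2 that hangs on the quaternary ring carbon. The key step exploits the 1,5-diketone array C(=O)–CH2–C–C–C(=O) that spans the two cis-substituted vicinal quaternary carbons of the cyclopentane ring. Folded into a cis-fused cyclobutanone, (1R,5R)-1,5-dimethylbicyclo[3.2.0]heptan-6-one, this CH2 is the only enolisable carbon. Its lithium enolate adds to the complete arene-bearing (Z)-enal in one aldol step, uniting a C9 and a C15 fragment. Alkenyl addition, oxidation and strain-driven retro-aldol opening of the four-membered ring later unveil both ketones.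

Key step: step 9

Assumption: the sense of induction of the oxazaborolidine catalyst on this symmetric alkene is not predicted here, so the catalyst antipode that leads to the (1R,5R) cycloadduct is the one used.

**Route**

Step 1
Reactants: 1 (triphenylphosphoranylidene)ketene; 2 2,2,2-trifluoroethanol; 3 acetyl chloride
Product: 6 2,2,2-trifluoroethyl buta-2,3-dienoate, via ester ylide 4 (not isolated), via ketene 5 (not isolated)
Conditions: 1 + 2, toluene, 80 °C; then Et3N, 3 added slowly, CH2Cl2, 0 °C to rt
Reagents that add atoms: none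
Why: The alcohol adds to the cumulated ylide to give the stabilised ester ylide, which should undergo a Wittig reaction with ketene generated from acetyl chloride and Et3N to give the allenoate.

Step 2
Reactants: 6 2,2,2-trifluoroethyl buta-2,3-dienoate; 7 1,2-dimethylcyclopentene
Product: 8 2,2,2-trifluoroethyl (2E)-[(1R,5R)-1,5-dimethylbicyclo[3.2.0]heptan-6-ylidene]acetate
Conditions: chiral B-(o-tolyl)oxazaborolidine from α,α-diphenylprolinol (20 mol %), AlBr3 (16 mol %), 7 (3 equiv), CH2Cl2, −78 to −40 °C
Reagents that add atoms: none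
Why: In this Lewis acid-catalysed enantioselective allenoate–alkene [2+2] cycloaddition the electron-rich alkene attacks the β-carbon of the activated allenoate and the γ-carbon closes the ring, so the four-membered ring is necessarily cis-fused and both quaternary stereocentres are set at once, their absolute sense by the catalyst distinguishing the two ends of the symmetric alkene (the exocyclic alkene geometry is of no consequence).

Step 3
Reactants: 8 2,2,2-trifluoroethyl (2E)-[(1R,5R)-1,5-dimethylbicyclo[3.2.0]heptan-6-ylidene]acetate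
Product: 10 (1R,5R)-1,5-dimethylbicyclo[3.2.0]heptan-6-one, via ozonide 9 (not isolated)
Conditions: O3, CH2Cl2, −78 °C; then Me2S, −78 °C to rt
Reagents that add atoms: ozone, [O-][O+]=O
Why: Ozonolysis with reductive work-up should cleave the exocyclic enoate to the cyclobutanone without touching the two quaternary stereocentres.

Step 4
Reactants: 11 4-methoxy-2-methylphenol
Product: 12 2-bromo-4-methoxy-6-methylphenol
Conditions: NBS, i-Pr2NH (10 mol %), CH2Cl2, 0 °C
Reagents that add atoms: N-bromosuccinimide, O=C1CCC(=O)N1Br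
Why: Amine-mediated electrophilic bromination of a phenol should go to the only free position ortho to the hydroxyl group, the para position being blocked by the methoxy group.

Step 5
Reactants: 12 2-bromo-4-methoxy-6-methylphenol
Product: 13 1-bromo-2,5-dimethoxy-3-methylbenzene
Conditions: MeI, K2CO3, acetone, reflux
Reagents that add atoms: iodomethane, CI
Why: Williamson O-methylation of the phenoxide should give the dimethyl ether, which survives all organometallic steps and is removed oxidatively at the end.

Step 6
Reactants: 13 1-bromo-2,5-dimethoxy-3-methylbenzene; 14 4-methyl-3,6-dihydro-2H-pyran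
Product: 16 (3Z)-5-(2,5-dimethoxy-3-methylphenyl)-3-methylpent-3-en-1-ol, via arylmagnesium bromide 15 (not isolated)
Conditions: Mg, THF, reflux; then 14, NiCl2(dppp) (5 mol %; dppp = 1,3-bis(diphenylphosphino)propane), THF–toluene, 60 °C; aq. NH4Cl
Reagents that add atoms: none
Why: In this nickel-catalysed Kumada-type allylic substitution, zerovalent nickel inserts into the allylic C–O bond of the cyclic ether and the aryl group is delivered to the unsubstituted CH2 terminus of the allylnickel alkoxide, so the cis geometry imposed by the ring should become the Z alkene because syn–anti exchange at the fully substituted terminus would need a tertiary σ-allyl nickel.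

Step 7
Reactants: 16 (3Z)-5-(2,5-dimethoxy-3-methylphenyl)-3-methylpent-3-en-1-ol
Product: 17 (3Z)-5-(2,5-dimethoxy-3-methylphenyl)-3-methylpent-3-enal
Conditions: Dess–Martin periodinane, NaHCO3, CH2Cl2, 0 °C; used at once
Reagents that add atoms: none
Why: Buffered Dess–Martin oxidation of a homoallylic alcohol should give the β,γ-unsaturated aldehyde without moving the double bond into conjugation.

Step 8
Reactants: 18 2-methylbut-3-yn-2-ol; 19 tributylstannane
Product: 20 (3E)-2-methyl-4-(tributylstannyl)but-3-en-2-ol
Conditions: PdCl2(PPh3)2 (2 mol %), THF, rt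
Reagents that add atoms: none
Why: Palladium-catalysed syn-hydrostannylation of the terminal alkyne should place tin on the terminal carbon, away from the bulky carbinol, which fixes the E geometry of the future enone.

Step 9
Reactants: 10 (1R,5R)-1,5-dimethylbicyclo[3.2.0]heptan-6-one; 17 (3Z)-5-(2,5-dimethoxy-3-methylphenyl)-3-methylpent-3-enal
Product: 22 (1R,5R)-7-[(3Z)-5-(2,5-dimethoxy-3-methylphenyl)-1-hydroxy-3-methylpent-3-en-1-yl]-1,5-dimethylbicyclo[3.2.0]heptan-6-one (mixture of diastereomers at C7 and the carbinol carbon), via lithium enolate 21 (not isolated)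
Conditions: LDA, THF, −78 °C; then 17, −78 °C; sat. aq. NH4Cl at −78 °C
Reagents that add atoms: none
Why: LDA removes a proton from C7, the only enolisable position of 10 because the other α-carbon (C5) is quaternary, and the lithium enolate adds to the aldehyde carbon of 17 through a closed six-membered transition state. This is a directed aldol addition, the ground-state equivalent of the first half of a De Mayo sequence, and it closes no ring. The two new stereocentres (C7 and the carbinol carbon) are not controlled and need not be, since step 11 returns C7 to CH2 and the carbinol to C=O, while C1 and C5 are untouched. The step needs C–C bond formation to outrun proton transfer from the acidic β,γ-unsaturated aldehyde and must leave the Z double bond out of conjugation; both are secured by the fast lithium aldol at −78 °C with a cold quench. Reversal is disfavoured because it would regenerate a strained cyclobutanone enolate.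

Step 10
Reactants: 22 aldol adduct (name as in step 9); 20 (3E)-2-methyl-4-(tributylstannyl)but-3-en-2-ol
Product: 24 (1R,5R)-7-[(3Z)-5-(2,5-dimethoxy-3-methylphenyl)-1-hydroxy-3-methylpent-3-en-1-yl]-6-[(1E)-3-hydroxy-3-methylbut-1-en-1-yl]-1,5-dimethylbicyclo[3.2.0]heptan-6-ol (mixture of diastereomers at C6 and C7 and the carbinol carbon), via dilithiated alkenyl reagent 23 (not isolated)
Conditions: 20 (3 equiv), n-BuLi (6 equiv), THF, −78 to 0 °C; CeCl3, −78 °C; then 22, −78 °C; aq. NH4Cl
Reagents that add atoms: none
Why: Tin–lithium exchange with retention gives the E alkenyllithium alkoxide, whose cerium derivative should add to the strained ketone in an organocerium 1,2-addition instead of enolising it; one equivalent is spent on the aldol hydroxyl, and the new carbinol centre is erased in step 11.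

Step 11
Reactants: 24 triol (name as in step 10)
Product: 26 (2E)-1-[(1R,2R)-2-{(4Z)-6-(2,5-dimethoxy-3-methylphenyl)-4-methyl-2-oxohex-4-en-1-yl}-1,2-dimethylcyclopentyl]-4-hydroxy-4-methylpent-2-en-1-one, via cyclobutanol β-hydroxy ketone 25 (not isolated)
Conditions: Dess–Martin periodinane, NaHCO3, CH2Cl2, 0 °C to rt; then Et3N, CH2Cl2, rt
Reagents that add atoms: none
Why: The periodinane oxidises only the secondary alcohol, and the resulting β-hydroxy ketone is a cyclobutanol that should undergo retro-aldol cleavage of the C6–C7 bond with release of ring strain (second half of a De Mayo sequence), so that all diastereomers converge on the 1,5-diketone with C7 as CH2 and C6 as the enone carbonyl.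

Step 12
Reactants: 26 diketone dimethyl ether (name as in step 11)
Product: 28 (2E)-1-[(1R,2R)-2-{(4Z)-6-(2,5-dihydroxy-3-methylphenyl)-4-methyl-2-oxohex-4-en-1-yl}-1,2-dimethylcyclopentyl]-4-hydroxy-4-methylpent-2-en-1-one (CNP0212540.1), via quinone 27 (not isolated)
Conditions: (NH4)2Ce(NO3)6, MeCN–H2O, 0 °C; then aq. Na2S2O4, EtOAc, rt, under argon
Reagents that add atoms: water, O
Why: Oxidative demethylation of the 1,4-dimethoxyarene by tetravalent cerium should give the quinone (its oxygens come from water, methanol leaves), and dithionite reduction then gives the hydroquinone while alkenes, ketones and the tertiary alcohol stay inert.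

**Compound list**

1 | (triphenylphosphoranylidene)ketene | O=C=C=P(c1ccccc1)(c1ccccc1)c1ccccc1 | starting material
2 | 2,2,2-trifluoroethanol | OCC(F)(F)F | starting material
3 | acetyl chloride | CC(=O)Cl | starting material
4 | 2,2,2-trifluoroethyl (triphenylphosphoranylidene)acetate | O=C(OCC(F)(F)F)C=P(c1ccccc1)(c1ccccc1)c1ccccc1 | intermediate
5 | ketene | C=C=O | intermediate
6 | 2,2,2-trifluoroethyl buta-2,3-dienoate | C=C=CC(=O)OCC(F)(F)F | intermediate
7 | 1,2-dimethylcyclopentene | CC1=C(C)CCC1 | starting material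
8 | 2,2,2-trifluoroethyl (2E)-[(1R,5R)-1,5-dimethylbicyclo[3.2.0]heptan-6-ylidene]acetate | C1[C@@]2(C)CCC[C@@]2(C)/C1=C/C(=O)OCC(F)(F)F | intermediate
9 | spiro-1,2,4-trioxolane (secondary ozonide) of 8, new centres unassigned | C1[C@@]2(C)CCC[C@@]2(C)C13OOC(C(=O)OCC(F)(F)F)O3 | intermediate
10 | (1R,5R)-1,5-dimethylbicyclo[3.2.0]heptan-6-one | C1[C@@]2(C)CCC[C@@]2(C)C1=O | intermediate
11 | 4-methoxy-2-methylphenol | COc1ccc(O)c(C)c1 | starting material
12 | 2-bromo-4-methoxy-6-methylphenol | COc1cc(C)c(O)c(Br)c1 | intermediate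
13 | 1-bromo-2,5-dimethoxy-3-methylbenzene | COc1cc(C)c(OC)c(Br)c1 | intermediate
14 | 4-methyl-3,6-dihydro-2H-pyran | CC1=CCOCC1 | starting material
15 | (2,5-dimethoxy-3-methylphenyl)magnesium bromide | COc1cc(C)c(OC)c([Mg]Br)c1 | intermediate
16 | (3Z)-5-(2,5-dimethoxy-3-methylphenyl)-3-methylpent-3-en-1-ol | COc1cc(C)c(OC)c(C/C=C(C)\CCO)c1 | intermediate
17 | (3Z)-5-(2,5-dimethoxy-3-methylphenyl)-3-methylpent-3-enal | COc1cc(C)c(OC)c(C/C=C(C)\CC=O)c1 | intermediate
18 | 2-methylbut-3-yn-2-ol | CC(C)(O)C#C | starting material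
19 | tributylstannane | CCCC[SnH](CCCC)CCCC | starting material
20 | (3E)-2-methyl-4-(tributylstannyl)but-3-en-2-ol | CC(C)(O)/C=C/[Sn](CCCC)(CCCC)CCCC | intermediate
21 | lithium enolate of 10 (lithium (1R,5R)-1,5-dimethylbicyclo[3.2.0]hept-6-en-6-olate) | [Li]OC1=C[C@@]2(C)CCC[C@@]12C | intermediate
22 | (1R,5R)-7-[(3Z)-5-(2,5-dimethoxy-3-methylphenyl)-1-hydroxy-3-methylpent-3-en-1-yl]-1,5-dimethylbicyclo[3.2.0]heptan-6-one, C7 and carbinol carbon unassigned | COc1cc(C)c(OC)c(C/C=C(C)\CC(O)C2[C@@]3(C)CCC[C@@]3(C)C2=O)c1 | intermediate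
23 | dilithium salt of (3E)-4-lithio-2-methylbut-3-en-2-ol | [Li]/C=C/C(C)(C)O[Li] | intermediate
24 | (1R,5R)-7-[(3Z)-5-(2,5-dimethoxy-3-methylphenyl)-1-hydroxy-3-methylpent-3-en-1-yl]-6-[(1E)-3-hydroxy-3-methylbut-1-en-1-yl]-1,5-dimethylbicyclo[3.2.0]heptan-6-ol, C6, C7 and carbinol carbon unassigned | COc1cc(C)c(OC)c(C/C=C(C)\CC(O)C2[C@@]3(C)CCC[C@@]3(C)C2(O)/C=C/C(C)(C)O)c1 | intermediate
25 | (3Z)-5-(2,5-dimethoxy-3-methylphenyl)-1-{(1R,5R)-6-hydroxy-6-[(1E)-3-hydroxy-3-methylbut-1-en-1-yl]-1,5-dimethylbicyclo[3.2.0]heptan-7-yl}-3-methylpent-3-en-1-one, C6 and C7 unassigned | COc1cc(C)c(OC)c(C/C=C(C)\CC(=O)C2[C@@]3(C)CCC[C@@]3(C)C2(O)/C=C/C(C)(C)O)c1 | intermediate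
26 | (2E)-1-[(1R,2R)-2-{(4Z)-6-(2,5-dimethoxy-3-methylphenyl)-4-methyl-2-oxohex-4-en-1-yl}-1,2-dimethylcyclopentyl]-4-hydroxy-4-methylpent-2-en-1-one | COc1cc(C)c(OC)c(C/C=C(C)\CC(=O)C[C@@]2(C)CCC[C@@]2(C)C(=O)/C=C/C(C)(C)O)c1 | intermediate
27 | 2-{(2Z)-6-[(1R,2R)-2-((2E)-4-hydroxy-4-methylpent-2-enoyl)-1,2-dimethylcyclopentyl]-3-methyl-5-oxohex-2-en-1-yl}-6-methylcyclohexa-2,5-diene-1,4-dione | CC1=CC(=O)C=C(C/C=C(C)\CC(=O)C[C@@]2(C)CCC[C@@]2(C)C(=O)/C=C/C(C)(C)O)C1=O | intermediate
28 | (2E)-1-[(1R,2R)-2-{(4Z)-6-(2,5-dihydroxy-3-methylphenyl)-4-methyl-2-oxohex-4-en-1-yl}-1,2-dimethylcyclopentyl]-4-hydroxy-4-methylpent-2-en-1-one | C/C(=C/Cc1cc(O)cc(C)c1O)CC(=O)C[C@@]1(C)CCC[C@@]1(C)C(=O)/C=C/C(C)(C)O | target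

**Step count**

Total step count: 12.
Longest linear sequence: 8 steps (steps 4, 5, 6, 7, 9, 10, 11, 12).

**Steps most likely to fail**

Step 2. The tertiary cationic intermediate may lose a proton (ene-type pathway) instead of closing the hindered four-membered ring, or the catalyst may discriminate poorly between the two ends of the symmetric alkene. The fallback sets out from 7 and comes back to the route at 10, replacing catalyst control by a classical resolution. Thermal [2+2] cycloaddition of 7 with dichloroketene F1 (made in the flask from trichloroacetyl chloride and Zn–Cu couple, Et2O) should give racemic cis-7,7-dichloro-1,5-dimethylbicyclo[3.2.0]heptan-6-one F2. Reductive dechlorination (Zn, AcOH) should give racemic cis-1,5-dimethylbicyclo[3.2.0]heptan-6-one F3. Lithiated (S)-N,S-dimethyl-S-phenylsulfoximine F4 (from the commercial sulfoximine and n-BuLi, THF, −78 °C) adds to the ketone to give diastereomeric β-hydroxysulfoximines that should separate on silica. The β-hydroxysulfoximine of the (1R,5R) ketone F5 is then heated (toluene, reflux) to release 10.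

Step 6. Insertion of nickel into the unactivated allylic C–O bond may be slow, so that homocoupling of the Grignard reagent takes over, or equilibration of the allylnickel intermediate may erode the Z geometry. The fallback sets out from 13 (through its Grignard reagent 15) and comes back at 17, so step 7 is not needed. Commercial (2Z)-3-methylpent-2-en-4-yn-1-ol is converted by an Appel reaction (CBr4, PPh3, CH2Cl2, 0 °C) into (3Z)-5-bromo-3-methylpent-3-en-1-yne F6. Uncatalysed SN2 displacement by 15 (2.2 equiv, the first being consumed by the acetylenic C–H; THF, 0 °C) should give 2,5-dimethoxy-1-methyl-3-[(2Z)-3-methylpent-2-en-4-yn-1-yl]benzene F7, whose Z geometry comes from the purchased alcohol. Hydroboration of the terminal alkyne with dicyclohexylborane should give dicyclohexyl[(1E,3Z)-5-(2,5-dimethoxy-3-methylphenyl)-3-methylpenta-1,3-dien-1-yl]borane F8, and buffered oxidation (H2O2, pH 7, 0 °C) should give aldehyde 17.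

Step 10. Deprotonation at C7 or retro-aldol cleavage of the aldolate may outrun 1,2-addition of the basic alkenyl metal to the hindered ketone. The fallback sets out from 22 and comes back at 24. The dilithium salt of 2-methylbut-3-yn-2-ol F9 (from 18 and n-BuLi, THF, −78 °C) is a smaller and far less basic nucleophile. It should add to 22 to give (1R,5R)-7-[(3Z)-5-(2,5-dimethoxy-3-methylphenyl)-1-hydroxy-3-methylpent-3-en-1-yl]-6-(3-hydroxy-3-methylbut-1-yn-1-yl)-1,5-dimethylbicyclo[3.2.0]heptan-6-ol F10. Hydroxyl-directed trans-hydroalumination of the alkyne with NaAlH2(OCH2CH2OCH3)2 (THF, 0 °C to rt) and protonolysis should then give the E allylic alcohol 24.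

Further compounds
F1 | step 2 | dichloroketene | ClC(Cl)=C=O
F2 | step 2 | racemic cis-7,7-dichloro-1,5-dimethylbicyclo[3.2.0]heptan-6-one (racemate, cis ring fusion) | CC12CCCC1(C)C(=O)C2(Cl)Cl
F3 | step 2 | racemic cis-1,5-dimethylbicyclo[3.2.0]heptan-6-one (racemate, cis ring fusion) | CC12CCCC1(C)C(=O)C2
F4 | step 2 | lithiated (S)-N,S-dimethyl-S-phenylsulfoximine | [Li]C[S@@](=O)(=NC)c1ccccc1
F5 | step 2 | (1R,5R)-1,5-dimethyl-6-{[(S)-N-methyl-S-phenylsulfonimidoyl]methyl}bicyclo[3.2.0]heptan-6-ol, C6 unassigned | OC1(C[S@@](=O)(=NC)c3ccccc3)C[C@@]2(C)CCC[C@@]12C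
F6 | step 6 | (3Z)-5-bromo-3-methylpent-3-en-1-yne | BrC/C=C(C)\C#C
F7 | step 6 | 2,5-dimethoxy-1-methyl-3-[(2Z)-3-methylpent-2-en-4-yn-1-yl]benzene | COc1cc(C)c(OC)c(C/C=C(C)\C#C)c1
F8 | step 6 | dicyclohexyl[(1E,3Z)-5-(2,5-dimethoxy-3-methylphenyl)-3-methylpenta-1,3-dien-1-yl]borane | COc1cc(C)c(OC)c(C/C=C(C)\C=C\B(C2CCCCC2)C2CCCCC2)c1
F9 | step 10 | dilithium salt of 2-methylbut-3-yn-2-ol | [Li]C#CC(C)(C)O[Li]
F10 | step 10 | (1R,5R)-7-[(3Z)-5-(2,5-dimethoxy-3-methylphenyl)-1-hydroxy-3-methylpent-3-en-1-yl]-6-(3-hydroxy-3-methylbut-1-yn-1-yl)-1,5-dimethylbicyclo[3.2.0]heptan-6-ol, C6, C7 and carbinol carbon unassigned | COc1cc(C)c(OC)c(C/C=C(C)\CC(O)C2[C@@]3(C)CCC[C@@]3(C)C2(O)C#CC(C)(C)O)c1
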